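**Assumption:** the SMILES is taken literally. The dihydronaphthalene carries OMe at C8 (peri to C1), and the C1 aryl and C2 aroyl groups are cis, (1S,2S). This cis isomer is expected to be the less stable C2 epimer, so C2 is set last and never sees base afterwards.

## Retrosynthetic overview

1. Target 13 ⇐ global desilylation of hexa-TIPS ether 12; C2 of 12 ⇐ kinetic protonation of the C2 enolate of trans isomer 11, anti to the axial C1 aryl.
2. 11 ⇐ dehydration of tetralol 10 ⇐ enantioselective photoenolization/Diels–Alder of 2-benzylbenzaldehyde 6 (C1, C8a, C4a, C4) with enedione 9 (C2, C3). This one step forms C1–C2 and C3–C4 and sets C1.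
3. 6 ⇐ diarylmethane built from two copies of one arene (3-methoxycatechol bis-TIPS ether 2), using OMe-directed lithiation for all regiocontrol.
4. 9 ⇐ fumaryl chloride + 2 ArZnCl (double Pd acylation; both aryl groups come from bromide 7).
5. Ring order: both benzene rings are bought; the central carbocycle is the only ring formed (step 7).

(TIPS = triisopropylsilyl; ring numbering is that of the 1,2-dihydronaphthalene.)

## Route

**Step 1**
Reactants: 1, 3-methoxycatechol
Product: 2, 1-methoxy-2,3-bis(triisopropylsilyloxy)benzene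
Conditions: TIPSOTf (2.4 equiv), 2,6-lutidine, CH2Cl2, 0 °C → rt
Reagents that add atoms: triisopropylsilyl triflate, CC(C)[Si](OS(=O)(=O)C(F)(F)F)(C(C)C)C(C)C (two equivalents incorporated, one TIPS per phenol)
Why: Phenol O-silylation; TIPS survives BuLi, is not an ortho-director (so OMe alone steers the later lithiations), and all six phenols can be released together under non-basic fluoride conditions.

**Step 2**
Reactants: 2
Product: 3, 6-bromo-2-methoxy-3,4-bis(triisopropylsilyloxy)benzaldehyde
Conditions: n-BuLi, TMEDA, Et2O, 0 °C → rt; Me2NCH2CH2N(Me)CHO, −78 → −20 °C; n-BuLi (3 equiv), −20 °C; BrCl2C–CCl2Br, −78 °C → rt; aq. HCl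
Reagents that add atoms: N-formyl-N,N′,N′-trimethylethylenediamine, CN(C)CCN(C)C=O (gives CHO); 1,2-dibromotetrachloroethane, BrC(Cl)(Cl)C(Cl)(Cl)Br (gives Br)
Why: Directed ortho-metalation ortho to OMe, then formylation to an α-amino alkoxide that directs a second lithiation (Comins ortho-lithiation) to the only free ortho position, then electrophilic bromination.

**Step 3**
Reactants: 2 (lithiated in situ) and 3
Product: 4, (±)-[6-bromo-2-methoxy-3,4-bis(TIPSO)phenyl][2-methoxy-3,4-bis(TIPSO)phenyl]methanol
Conditions: 2, n-BuLi, TMEDA, Et2O, 0 °C → rt; then 3, THF, −78 °C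
Reagents that add atoms: none
Why: The same directed ortho-metalation gives the aryllithium, whose 1,2-addition to the aldehyde is much faster than Br/Li exchange at −78 °C; the carbinol centre is removed in step 4.

**Step 4**
Reactants: 4
Product: 5, 1-bromo-3-methoxy-2-{[2-methoxy-3,4-bis(TIPSO)phenyl]methyl}-4,5-bis(TIPSO)benzene
Conditions: Et3SiH, TFA, CH2Cl2, 0 °C
Reagents that add atoms: none
Why: Ionic hydrogenation through a diarylmethyl cation stabilised by a para-silyloxy group on each ring; aryl TIPS ethers and ArBr tolerate TFA.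

**Step 5**
Reactants: 5
Product: 6, 3-methoxy-2-{[2-methoxy-3,4-bis(TIPSO)phenyl]methyl}-4,5-bis(TIPSO)benzaldehyde
Conditions: t-BuLi (2.1 equiv), Et2O, −78 °C; DMF; aq. NH4Cl
Reagents that add atoms: N,N-dimethylformamide, CN(C)C=O
Why: Br/Li exchange and Bouveault formylation; exchange at −78 °C outruns deprotonation of the diarylmethane CH2, and the aldehyde ends up ortho to the benzyl group as photoenolization requires.

**Step 6**
Reactants: 7, (4-bromophenoxy)triisopropylsilane (2.2 equiv; two molecules are incorporated per molecule of 8), and 8, fumaryl chloride (1.0 equiv)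
Product: 9, (E)-1,4-bis[4-(triisopropylsilyloxy)phenyl]but-2-ene-1,4-dione
Conditions: 7 (2.2 equiv), n-BuLi (2.2 equiv), THF, −78 °C; ZnCl2 (2.3 equiv), −78 °C → 0 °C; then 8 (1.0 equiv), Pd(PPh3)4 (5 mol %), THF, 0 °C → rt
Reagents that add atoms: second equivalent of 7, (4-bromophenoxy)triisopropylsilane, Brc1ccc(O[Si](C(C)C)(C(C)C)C(C)C)cc1 (supplies the second 4-(TIPSO)phenyl group)
Why: Twofold Pd-catalysed Negishi acylation: each acid chloride group of 8 couples with one arylzinc chloride made from 7, so 9 contains two aryl units from 7 and the C4 unit of 8, with retention of the E alkene; arylzinc chlorides do not add conjugatively to the enedione without copper.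

**Step 7 (key step)**
Reactants: 6 and 9
Product: 10, the (1S,2R,3S,4S)-tetralol: 1-aryl, 3-aroyl and 4-OH mutually cis, 2-aroyl trans to them
Conditions: Ti(OiPr)4 (2 equiv), TADDOL (2.2 equiv, one antipode, selected for 1S), 4 Å MS, toluene, degassed, 366 nm LED, rt; Rochelle salt work-up
Reagents that add atoms: none
Why: Proposed new method: excitation of the aldehyde, 1,5-H transfer from the doubly benzylic CH2 and relaxation give the (E,E)-hydroxy-o-quinodimethane (OH and aryl both "out"), which is held as a Ti(IV) dienolate on the TADDOLate–Ti centre that also binds a C=O of 9, so an endo [4+2] on one diene face forms C1–C2 and C3–C4 and sets C1 as S; the closest known reaction is the Ti(OiPr)4/TADDOL-mediated enantioselective photoenolization/Diels–Alder of 2-methylbenzaldehydes with enones, extended here to a 2-benzyl aldehyde and an acyclic enedione. The facial sense of the ligand is not predicted. Only C1 must be right, so photo E/Z scrambling of 9 and the C2–C4 diastereomer ratio do not matter.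

**Step 8**
Reactants: 10
Product: 11, the (1S,2R)-trans-1,2-dihydronaphthalene hexa-TIPS ether
Conditions: MsCl, Et3N, DMAP (cat.), CH2Cl2, 0 °C → rt, degassed
Reagents that add atoms: none
Why: Mesylation and E1cB dehydration of the benzylic β-hydroxy ketone give the C3=C4 enone, removing the C3 and C4 stereocentres; C2 settles mainly as the trans-diaxial epimer and the non-acidic C1–H is untouched.

**Step 9**
Reactants: 11
Product: 12, the (1S,2S)-cis hexa-TIPS ether
Conditions: LiHMDS (1.3 equiv), THF, −78 °C, degassed; then AcOH (excess) in THF, −78 °C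
Reagents that add atoms: none
Why: Kinetic enolate protonation: the C1 aryl is held pseudoaxial by the C8-OMe and by A(1,3) strain with the exocyclic enolate, so the proton enters C2 (the α-carbon of the extended enolate) from the opposite face and the aroyl ends up cis to the aryl (2S); any cis material from step 8 converges to the same product.

**Step 10**
Reactants: 12
Product: 13, the target
Conditions: KHF2, MeOH/THF, rt, Ar; pH 6 buffer work-up
Reagents that add atoms: none
Why: Bifluoride cleavage of the six aryl silyl ethers under weakly acidic conditions, with no phenoxide or amine base to enolise C2; the aryl OMe groups and the enone are inert.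

## Compound list

1 | 3-methoxycatechol | COc1cccc(O)c1O | starting material
2 | 1-methoxy-2,3-bis(triisopropylsilyloxy)benzene | COc1cccc(O[Si](C(C)C)(C(C)C)C(C)C)c1O[Si](C(C)C)(C(C)C)C(C)C | intermediate
3 | 6-bromo-2-methoxy-3,4-bis(TIPSO)benzaldehyde | COc1c(C=O)c(Br)cc(O[Si](C(C)C)(C(C)C)C(C)C)c1O[Si](C(C)C)(C(C)C)C(C)C | intermediate
4 | (±)-[6-bromo-2-methoxy-3,4-bis(TIPSO)phenyl][2-methoxy-3,4-bis(TIPSO)phenyl]methanol | COc1c(C(O)c2ccc(O[Si](C(C)C)(C(C)C)C(C)C)c(O[Si](C(C)C)(C(C)C)C(C)C)c2OC)c(Br)cc(O[Si](C(C)C)(C(C)C)C(C)C)c1O[Si](C(C)C)(C(C)C)C(C)C | intermediate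
5 | 1-bromo-3-methoxy-2-{[2-methoxy-3,4-bis(TIPSO)phenyl]methyl}-4,5-bis(TIPSO)benzene | COc1c(Cc2ccc(O[Si](C(C)C)(C(C)C)C(C)C)c(O[Si](C(C)C)(C(C)C)C(C)C)c2OC)c(Br)cc(O[Si](C(C)C)(C(C)C)C(C)C)c1O[Si](C(C)C)(C(C)C)C(C)C | intermediate
6 | 3-methoxy-2-{[2-methoxy-3,4-bis(TIPSO)phenyl]methyl}-4,5-bis(TIPSO)benzaldehyde | COc1c(Cc2ccc(O[Si](C(C)C)(C(C)C)C(C)C)c(O[Si](C(C)C)(C(C)C)C(C)C)c2OC)c(C=O)cc(O[Si](C(C)C)(C(C)C)C(C)C)c1O[Si](C(C)C)(C(C)C)C(C)C | intermediate
7 | (4-bromophenoxy)triisopropylsilane | Brc1ccc(O[Si](C(C)C)(C(C)C)C(C)C)cc1 | starting material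
8 | fumaryl chloride | O=C(Cl)/C=C/C(=O)Cl | starting material
9 | (E)-1,4-bis[4-(TIPSO)phenyl]but-2-ene-1,4-dione | O=C(/C=C/C(=O)c1ccc(O[Si](C(C)C)(C(C)C)C(C)C)cc1)c1ccc(O[Si](C(C)C)(C(C)C)C(C)C)cc1 | intermediate
10 | [(1S,2R,3S,4S)-4-hydroxy-8-methoxy-1-[2-methoxy-3,4-bis(TIPSO)phenyl]-6,7-bis(TIPSO)-1,2,3,4-tetrahydronaphthalene-2,3-diyl]bis{[4-(TIPSO)phenyl]methanone} | COc1c([C@H]2c3c(cc(O[Si](C(C)C)(C(C)C)C(C)C)c(O[Si](C(C)C)(C(C)C)C(C)C)c3OC)[C@@H](O)[C@@H](C(=O)c3ccc(O[Si](C(C)C)(C(C)C)C(C)C)cc3)[C@@H]2C(=O)c2ccc(O[Si](C(C)C)(C(C)C)C(C)C)cc2)ccc(O[Si](C(C)C)(C(C)C)C(C)C)c1O[Si](C(C)C)(C(C)C)C(C)C | intermediate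
11 | (1S,2R)-trans hexa-TIPS ether (C2 epimer of 12) | COc1c([C@H]2c3c(cc(O[Si](C(C)C)(C(C)C)C(C)C)c(O[Si](C(C)C)(C(C)C)C(C)C)c3OC)C=C(C(=O)c3ccc(O[Si](C(C)C)(C(C)C)C(C)C)cc3)[C@@H]2C(=O)c2ccc(O[Si](C(C)C)(C(C)C)C(C)C)cc2)ccc(O[Si](C(C)C)(C(C)C)C(C)C)c1O[Si](C(C)C)(C(C)C)C(C)C | intermediate
12 | (1S,2S)-cis hexa-TIPS ether of the target | COc1c([C@H]2c3c(cc(O[Si](C(C)C)(C(C)C)C(C)C)c(O[Si](C(C)C)(C(C)C)C(C)C)c3OC)C=C(C(=O)c3ccc(O[Si](C(C)C)(C(C)C)C(C)C)cc3)[C@H]2C(=O)c2ccc(O[Si](C(C)C)(C(C)C)C(C)C)cc2)ccc(O[Si](C(C)C)(C(C)C)C(C)C)c1O[Si](C(C)C)(C(C)C)C(C)C | intermediate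
13 | [(1S,2S)-1-(3,4-dihydroxy-2-methoxyphenyl)-6,7-dihydroxy-8-methoxy-1,2-dihydronaphthalene-2,3-diyl]bis[(4-hydroxyphenyl)methanone] | COc1c([C@H]2c3c(cc(O)c(O)c3OC)C=C(C(=O)c3ccc(O)cc3)[C@H]2C(=O)c2ccc(O)cc2)ccc(O)c1O | target

## Summary

Total steps: 10. Longest linear sequence: 9 (steps 1–5, 7–10).

Three steps most likely to fail, each with a fallback that changes the approach:

1. **Step 7 (asymmetric photoenolization/Diels–Alder).** Risks are competing photochemistry of the enedione, low ee, and an unfavourable dienol geometry next to the C8-OMe. Fallback: set C1 without a cycloaddition. Make the chalcone from 3 and 4′-(TIPSO)acetophenone, add the arylboronic acid derived from lithiated 2 by Rh/chiral-diene conjugate addition (Hayashi–Miyaura), α-phenacylate the ketone, convert ArBr to ArCHO by Pd-catalysed formylation, and close the ring by intramolecular aldol condensation to reach 11.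

2. **Step 9 (contra-thermodynamic kinetic protonation).** Risks are poor facial selectivity, γ-protonation, or re-epimerisation on warming. Fallback: obtain cis from a suprafacial cycloaddition instead. Use the (Z)-enedione (mCPBA ring-opening of 2,5-bis(4-TIPSO-phenyl)furan) in a thermal endo Diels–Alder with the hydroxy-o-quinodimethane released from the benzocyclobutenol (formed by irradiating 6 alone). This gives the all-cis adduct, which is dehydrated under neutral conditions (Burgess reagent) so C2 is never enolised.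

3. **Step 10 (sixfold desilylation of the epimerisable, oxidation-prone cis compound).** Risks are C2 epimerisation or catechol oxidation during a slow deprotection. Fallback: reorder the endgame. Desilylate at the robust trans stage (11), per-trimethylsilylate the hexaphenol in situ (BSA), enolise with LiHMDS at −78 °C, and quench with AcOH then dilute aqueous acid. Kinetic C2 protonation and loss of the labile TMS ethers then occur in the same quench, with no separate deprotection on the cis compound.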